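**Plan**

- Retrosynthesis: C8–ethyl and C8–C9 are cut first (two Negishi couplings on a C7 gem-dibromoalkene), then C7=C8 (dibromo-olefination of a C7 aldehyde that comes from a C7,C8-diol), C3–H (hydride to a C3 peroxycarbenium ion), the ring bond O1–C6 (peroxide oxygen opening a C6–C7 epoxide), C2–C3 (Reformatsky–Negishi coupling) and C4–C5 (Ireland–Claisen).
- Forward: the acyclic C3–C8 chain is assembled first, C1–C2 is attached as a 3-methylidene ester, epoxidation and ozonolysis in methanol follow, the only ring (the 1,2-dioxane) closes in step 11, and the C7–C14 side chain is joined last at the dibromoalkene.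
- Enabling feature: ring oxygen O1 sits on the quaternary carbon C6, whose neighbour C7 can carry oxygen, so C6–C7 can be the epoxide of an (E)-allylic alcohol. C3, four atoms away, holds O2–O1H as a methoxy hydroperoxy ketal, so closure of the ring O1–O2–C3–C4–C5–C6 is a 6-exo opening at the tertiary epoxide carbon with inversion.
- C3 is carried at the ketone oxidation level through the ring closure. A carbon nucleophile adding to a C3–H peroxycarbenium ion would be expected to enter axially, cis to both ring ethyl groups; hydride adding to the C3-substituted ion leaves the acetate arm equatorial, as the target requires.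
- Stereochemistry: C4 by chirality transfer from a kinetically resolved carbinol through a chair Ireland–Claisen transition state; C6 by D-(−)-tartrate epoxidation and inversion in step 11; C3 by axial hydride delivery; C10 by Zr-catalysed asymmetric carboalumination; the (E)-C7=C8 bond by a trans-selective and then a stereoretentive Negishi coupling.

Key step: step 11

Remark on the chemistry: atom labels follow the target (C1 ester carbon, ring atoms O1, O2, C3–C6, side chain C7–C14); the ketal carbon C3 of 20–23 is a mixture of epimers, which is immaterial because C3 becomes trigonal in step 14.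

**Step 1**
Reactants: 1 2-bromobut-1-ene; 2 (tert-butyldimethylsilyloxy)acetaldehyde
Product: 4 rac-1-[(tert-butyldimethylsilyl)oxy]-3-methylidenepentan-2-ol, via but-1-en-2-ylmagnesium bromide 3 (not isolated)
Conditions: Mg, THF, 40 °C; then 2, THF, −78 → 0 °C; H2O
Reagents that add atoms: magnesium [Mg] (retained only in 3)
Why: Grignard addition of the alkenylmagnesium reagent to the aldehyde gives the 2-substituted allylic alcohol; the carbinol centre forms as a racemate and is resolved in step 2.

**Step 2**
Reactants: 4 racemic allylic alcohol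
Product: 5 (2R)-1-[(tert-butyldimethylsilyl)oxy]-3-methylidenepentan-2-ol
Conditions: Ti(OiPr)4, D-(−)-diisopropyl tartrate, t-BuOOH (0.6 equiv), 4 Å MS, CH2Cl2, −20 °C
Reagents that add atoms: none
Why: Sharpless kinetic resolution: with the D-(−)-tartrate the (S)-alcohol is epoxidised faster and the (R)-alcohol is recovered (the CIP labels are the reverse of those of simple alkyl carbinols because CH2OSi outranks the alkenyl group), so the carbinol centre is fixed by reagent control.

**Step 3**
Reactants: 5 (R)-allylic alcohol; 6 butanoyl chloride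
Product: 7 (2R)-1-[(tert-butyldimethylsilyl)oxy]-3-methylidenepentan-2-yl butanoate
Conditions: pyridine, DMAP (cat.), CH2Cl2, 0 °C → rt
Reagents that add atoms: none
Why: DMAP-catalysed O-acylation of the secondary alcohol, with retention at the carbinol carbon.

**Step 4**
Reactants: 7 allylic butanoate
Product: 10 (2R,4E)-6-[(tert-butyldimethylsilyl)oxy]-2,4-diethylhex-4-enoic acid, via (E)-silyl ketene acetal 8 (not isolated), via trimethylsilyl ester 9 (not isolated)
Conditions: LiN(iPr)2, THF, −78 °C; Me3SiCl, −78 °C → rt, then 50 °C; H2O, dilute citric acid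
Reagents that add atoms: chlorotrimethylsilane C[Si](C)(C)Cl (retained only in 8 and 9)
Why: Ireland–Claisen rearrangement: kinetic enolisation in THF gives the (E)-ketene acetal, and the chair transition state with CH2OTBS equatorial forms C4–C5, transfers the carbinol chirality to C4 (R; C2 of 10) and gives the (E)-trisubstituted C6=C7 alkene; any (Z)-ketene acetal would end as the C4 epimer, which becomes a separable diastereomer after step 9.

**Step 5**
Reactants: 10 acid
Product: 12 (3R,5E)-7-[(tert-butyldimethylsilyl)oxy]-3,5-diethylhept-5-en-2-one, via dilithium gem-diolate 11 (not isolated)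
Conditions: MeLi (2.2 equiv), Et2O, 0 °C; inverse quench into cold H2O
Reagents that add atoms: methyllithium [Li]C
Why: Addition of methyllithium to the lithium carboxylate stops at the gem-diolate, which collapses to the methyl ketone only on hydrolysis, so no ketone meets base and C4 is not enolised (organolithium ketone synthesis from a carboxylic acid).

**Step 6**
Reactants: 12 methyl ketone
Product: 14 (3R,5E)-7-[(tert-butyldimethylsilyl)oxy]-3,5-diethylhepta-1,5-dien-2-yl trifluoromethanesulfonate, via potassium enolate 13 (not isolated)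
Conditions: KN(SiMe3)2, THF, −78 °C (ketone added to base); PhNTf2, −78 → 0 °C
Reagents that add atoms: N-phenylbis(trifluoromethanesulfonimide) O=S(=O)(N(c1ccccc1)S(=O)(=O)C(F)(F)F)C(F)(F)F; potassium bis(trimethylsilyl)amide C[Si](C)(C)[N-][Si](C)(C)C.[K+] (potassium retained only in 13)
Why: Kinetic deprotonation at the unhindered methyl group and O-triflation give the terminal enol triflate; the tertiary C4–H is not removed under these conditions.

**Step 7**
Reactants: 14 enol triflate; 15 methyl bromoacetate
Product: 17 methyl (4R,6E)-8-[(tert-butyldimethylsilyl)oxy]-4,6-diethyl-3-methylideneoct-6-enoate, via Reformatsky reagent 16 (not isolated)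
Conditions: 15, Zn, THF, rt (gives 16); then 14, Pd(PPh3)4 (5 mol %), THF, 55 °C
Reagents that add atoms: zinc [Zn] (retained only in 16)
Why: Negishi-type cross-coupling of a Reformatsky reagent with an alkenyl triflate under zerovalent palladium catalysis forms C2–C3 and gives the deconjugated 3-methylidene ester, whose exocyclic carbon is the handle for ozonolysis; no stereocentre is touched.

**Step 8**
Reactants: 17 silyl ether
Product: 18 methyl (4R,6E)-4,6-diethyl-8-hydroxy-3-methylideneoct-6-enoate
Conditions: HF·pyridine, pyridine, THF, 0 °C → rt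
Reagents that add atoms: none
Why: Fluoride-mediated cleavage of the primary allylic silyl ether under buffered, slightly acidic conditions, which avoids base-induced migration of the 3-methylidene double bond into conjugation.

**Step 9**
Reactants: 18 allylic alcohol
Product: 19 methyl (4R)-4-{[(2R,3R)-2-ethyl-3-(hydroxymethyl)oxiran-2-yl]methyl}-3-methylidenehexanoate
Conditions: Ti(OiPr)4 (10 mol %), D-(−)-diethyl tartrate (12 mol %), t-BuOOH, 4 Å MS, CH2Cl2, −20 °C
Reagents that add atoms: tert-butyl hydroperoxide CC(C)(C)OO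
Why: Sharpless asymmetric epoxidation of a 3,3-disubstituted (E)-allylic alcohol; the D-(−)-tartrate gives the (2R,3R)-epoxide (C6 and C7) by reagent control, and the non-allylic 1,1-disubstituted alkene is left alone.

**Step 10**
Reactants: 19 epoxy alcohol
Product: 20 methyl (4R)-4-{[(2R,3R)-2-ethyl-3-(hydroxymethyl)oxiran-2-yl]methyl}-3-hydroperoxy-3-methoxyhexanoate (C3 epimers)
Conditions: O3, CH2Cl2/MeOH, NaHCO3, −78 °C; N2 purge; no reductive work-up
Reagents that add atoms: ozone [O-][O+]=O; methanol CO
Why: Ozonolysis by the Criegee mechanism: the primary ozonide of the 1,1-disubstituted alkene fragments to formaldehyde and the more substituted C3 carbonyl oxide, which methanol traps as the methoxy hydroperoxy ketal; C3 forms unselectively, which is of no consequence.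

**Step 11**
Reactants: 20 epoxy hydroperoxy ketal
Product: 21 methyl 2-[(4R,6S)-6-[(1R)-1,2-dihydroxyethyl]-4,6-diethyl-3-methoxy-1,2-dioxan-3-yl]acetate (C3 epimers)
Conditions: CSA (10 mol %), CH2Cl2, 0 °C
Reagents that add atoms: none
Why: CSA protonates the epoxide oxygen and the terminal oxygen of the C3 methoxy hydroperoxy ketal attacks the tertiary carbon C6 from the rear, forming O1–C6 and releasing the C7 hydroxyl. The closest known reaction types are the acid-promoted intramolecular opening of epoxides by hydroperoxides and the cyclisation of ozonolysis-derived hydroperoxy acetals onto tethered electrophiles. The 1,2-dioxane ring (O1, O2, C3, C4, C5, C6) closes in the 6-exo-tet mode. C6 becomes (S) by inversion of the (R)-epoxide carbon installed by the D-(−)-tartrate epoxidation, while C7 keeps its configuration and C4 is untouched. The step needs attack at C6 and not at C7, and by the hydroperoxide and not by the C8 hydroxyl or the methoxy oxygen: the tertiary carbon carries the developing positive charge, the exo mode is favoured over the 7-endo alternative, the hydroperoxide is the most nucleophilic oxygen (alpha effect), and the C8 hydroxyl could only close a four-membered ring. The ketal next to the ester CH2 ionises slowly, so catalytic acid at 0 °C should leave C3 intact.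

**Step 12**
Reactants: 21 dioxane diol
Product: 22 methyl 2-[(4R,6S)-4,6-diethyl-6-formyl-3-methoxy-1,2-dioxan-3-yl]acetate (C3 epimers)
Conditions: NaIO4, THF/H2O, 0 °C → rt
Reagents that add atoms: none
Why: Periodate glycol cleavage removes C8 and unmasks the C7 aldehyde; the dialkyl peroxide is inert to periodate and C6, having no hydrogen, cannot epimerise.

**Step 13**
Reactants: 22 aldehyde
Product: 23 methyl 2-[(4R,6S)-6-(2,2-dibromoethenyl)-4,6-diethyl-3-methoxy-1,2-dioxan-3-yl]acetate (C3 epimers)
Conditions: CBr4, PPh3, Zn, CH2Cl2, rt (ylide preformed); then 22, 0 °C → rt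
Reagents that add atoms: carbon tetrabromide BrC(Br)(Br)Br
Why: Ramirez dibromo-olefination (first stage of the Corey–Fuchs sequence) with a preformed ylide, so that little free phosphine meets the peroxide, which at this stage is flanked by two fully substituted carbons (C3 and C6) and should therefore react only slowly with phosphines.

**Step 14**
Reactants: 23 methoxy ketal
Product: 24 methyl 2-[(3S,4R,6S)-6-(2,2-dibromoethenyl)-4,6-diethyl-1,2-dioxan-3-yl]acetate
Conditions: Et3SiH, Me3SiOTf (0.3 equiv), CH2Cl2, −78 → −40 °C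
Reagents that add atoms: none
Why: Proposed new method: Me3SiOTf silylates the more basic exocyclic methoxy oxygen, Me3SiOMe leaves, and the cyclic peroxycarbenium ion (O2=C3) is reduced by Et3SiH, a hydride donor at least as nucleophilic as the allylsilanes known to trap such ions; the ion adopts the half-chair with the C4 and C6 ethyl groups pseudo-equatorial (the other half-chair would place them syn-diaxial), and hydride enters along the axial trajectory on the face opposite the axial dibromoethenyl group, which leaves the CH2CO2Me arm equatorial and sets C3 as (S), trans to the C4 ethyl group; the closest known reaction types are the Et3SiH/Lewis acid reduction of cyclic ketals and hemiketals through oxocarbenium ions (ionic hydrogenation with axial hydride delivery) and the Lewis acid-mediated substitution of cyclic peroxyketals by allylsilanes and silyl ketene acetals.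

**Step 15**
Reactants: 25 1-hexene
Product: 27 (3S)-3-(iodomethyl)heptane, via (2-ethylhexyl)diethylalane 26 (not isolated)
Conditions: Et3Al, (+)-(NMI)2ZrCl2 [(+)-bis(1-neomenthylindenyl)zirconium dichloride] (5 mol %), CH2Cl2, rt; then I2, THF, 0 °C → rt
Reagents that add atoms: triethylaluminium CC[Al](CC)CC; iodine II
Why: Zirconium-catalysed asymmetric carboalumination (ZACA reaction): enantioface-selective ethylalumination of the terminal alkene sets C10 as (S) under catalyst control [the (+)-catalyst is the antipode of the one that gives (R)-2-alkylalkan-1-ols], and iodinolysis of the C–Al bond gives the iodide with retention.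

**Step 16**
Reactants: 24 dibromoalkene; 27 (S)-iodide
Product: 29 methyl 2-[(3S,4R,6S)-6-[(1Z,4S)-2-bromo-4-ethyloct-1-en-1-yl]-4,6-diethyl-1,2-dioxan-3-yl]acetate, via (2S)-2-ethylhexylzinc iodide 28 (not isolated)
Conditions: 27, Zn dust (activated), DMF, 45 °C (gives 28); then 24, Pd(DPEphos)Cl2 (5 mol %), THF/DMF, 0 °C → rt
Reagents that add atoms: zinc [Zn] (retained only in 28)
Why: Negishi coupling as a trans-selective monoalkylation of a 1,1-dibromoalkene: oxidative addition occurs at the C–Br bond trans to the bulky C6 substituent, so the C9 chain ends trans to C6; saturated dialkyl peroxides and esters are compatible with alkylzinc halides and zerovalent palladium at room temperature.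

**Step 17**
Reactants: 29 (Z)-bromoalkene
Product: 30 methyl 2-[(3S,4R,6S)-6-[(1E,4S)-2,4-diethyloct-1-en-1-yl]-4,6-diethyl-1,2-dioxan-3-yl]acetate (target)
Conditions: Et2Zn, Pd(tBu3P)2 (5 mol %), THF, rt
Reagents that add atoms: diethylzinc CC[Zn]CC
Why: Second Negishi coupling with retention of alkene geometry: the bulky electron-rich phosphine favours oxidative addition at the hindered bromide and reductive elimination over β-hydride elimination, placing the ethyl group cis to C6 and completing the (E)-trisubstituted alkene.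

**Compound list**

1 | 2-bromobut-1-ene | C=C(Br)CC | starting material
2 | (tert-butyldimethylsilyloxy)acetaldehyde | CC(C)(C)[Si](C)(C)OCC=O | starting material
3 | but-1-en-2-ylmagnesium bromide | C=C(CC)[Mg]Br | intermediate
4 | rac-1-[(tert-butyldimethylsilyl)oxy]-3-methylidenepentan-2-ol | C=C(CC)C(O)CO[Si](C)(C)C(C)(C)C | intermediate
5 | (2R)-1-[(tert-butyldimethylsilyl)oxy]-3-methylidenepentan-2-ol | C=C(CC)[C@@H](O)CO[Si](C)(C)C(C)(C)C | intermediate
6 | butanoyl chloride | CCCC(=O)Cl | starting material
7 | (2R)-1-[(tert-butyldimethylsilyl)oxy]-3-methylidenepentan-2-yl butanoate | CCCC(=O)O[C@@H](CO[Si](C)(C)C(C)(C)C)C(=C)CC | intermediate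
8 | (E)-trimethylsilyl ketene acetal of 7 [(1E)-1-(trimethylsilyloxy)but-1-en-1-yl ether of 5] | CC/C=C(/O[Si](C)(C)C)O[C@@H](CO[Si](C)(C)C(C)(C)C)C(=C)CC | intermediate
9 | trimethylsilyl (2R,4E)-6-[(tert-butyldimethylsilyl)oxy]-2,4-diethylhex-4-enoate | CC(C)(C)[Si](C)(C)OC/C=C(\CC)C[C@@H](CC)C(=O)O[Si](C)(C)C | intermediate
10 | (2R,4E)-6-[(tert-butyldimethylsilyl)oxy]-2,4-diethylhex-4-enoic acid | CC(C)(C)[Si](C)(C)OC/C=C(\CC)C[C@@H](CC)C(=O)O | intermediate
11 | dilithium (3R,5E)-7-[(tert-butyldimethylsilyl)oxy]-3,5-diethylhept-5-ene-2,2-diolate | CC(C)(C)[Si](C)(C)OC/C=C(\CC)C[C@@H](CC)C(C)([O-])[O-].[Li+].[Li+] | intermediate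
12 | (3R,5E)-7-[(tert-butyldimethylsilyl)oxy]-3,5-diethylhept-5-en-2-one | CC(C)(C)[Si](C)(C)OC/C=C(\CC)C[C@@H](CC)C(C)=O | intermediate
13 | potassium (3R,5E)-7-[(tert-butyldimethylsilyl)oxy]-3,5-diethylhepta-1,5-dien-2-olate | CC(C)(C)[Si](C)(C)OC/C=C(\CC)C[C@@H](CC)C(=C)[O-].[K+] | intermediate
14 | (3R,5E)-7-[(tert-butyldimethylsilyl)oxy]-3,5-diethylhepta-1,5-dien-2-yl trifluoromethanesulfonate | CC(C)(C)[Si](C)(C)OC/C=C(\CC)C[C@@H](CC)C(=C)OS(=O)(=O)C(F)(F)F | intermediate
15 | methyl bromoacetate | COC(=O)CBr | starting material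
16 | bromo(2-methoxy-2-oxoethyl)zinc | COC(=O)C[Zn]Br | intermediate
17 | methyl (4R,6E)-8-[(tert-butyldimethylsilyl)oxy]-4,6-diethyl-3-methylideneoct-6-enoate | CC(C)(C)[Si](C)(C)OC/C=C(\CC)C[C@@H](CC)C(=C)CC(=O)OC | intermediate
18 | methyl (4R,6E)-4,6-diethyl-8-hydroxy-3-methylideneoct-6-enoate | OC/C=C(\CC)C[C@@H](CC)C(=C)CC(=O)OC | intermediate
19 | methyl (4R)-4-{[(2R,3R)-2-ethyl-3-(hydroxymethyl)oxiran-2-yl]methyl}-3-methylidenehexanoate | OC[C@H]1O[C@]1(CC)C[C@@H](CC)C(=C)CC(=O)OC | intermediate
20 | methyl (4R)-4-{[(2R,3R)-2-ethyl-3-(hydroxymethyl)oxiran-2-yl]methyl}-3-hydroperoxy-3-methoxyhexanoate (C3 epimers) | OC[C@H]1O[C@]1(CC)C[C@@H](CC)C(OC)(OO)CC(=O)OC | intermediate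
21 | methyl 2-[(4R,6S)-6-[(1R)-1,2-dihydroxyethyl]-4,6-diethyl-3-methoxy-1,2-dioxan-3-yl]acetate (C3 epimers) | OC[C@@H](O)[C@]1(CC)C[C@@H](CC)C(OC)(CC(=O)OC)OO1 | intermediate
22 | methyl 2-[(4R,6S)-4,6-diethyl-6-formyl-3-methoxy-1,2-dioxan-3-yl]acetate (C3 epimers) | O=C[C@]1(CC)C[C@@H](CC)C(OC)(CC(=O)OC)OO1 | intermediate
23 | methyl 2-[(4R,6S)-6-(2,2-dibromoethenyl)-4,6-diethyl-3-methoxy-1,2-dioxan-3-yl]acetate (C3 epimers) | BrC(Br)=C[C@]1(CC)C[C@@H](CC)C(OC)(CC(=O)OC)OO1 | intermediate
24 | methyl 2-[(3S,4R,6S)-6-(2,2-dibromoethenyl)-4,6-diethyl-1,2-dioxan-3-yl]acetate | BrC(Br)=C[C@]1(CC)C[C@@H](CC)[C@H](CC(=O)OC)OO1 | intermediate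
25 | 1-hexene | C=CCCCC | starting material
26 | diethyl[(2S)-2-ethylhexyl]alumane | CCCC[C@H](CC)C[Al](CC)CC | intermediate
27 | (3S)-3-(iodomethyl)heptane | CCCC[C@H](CC)CI | intermediate
28 | [(2S)-2-ethylhexyl](iodo)zinc | CCCC[C@H](CC)C[Zn]I | intermediate
29 | methyl 2-[(3S,4R,6S)-6-[(1Z,4S)-2-bromo-4-ethyloct-1-en-1-yl]-4,6-diethyl-1,2-dioxan-3-yl]acetate | CCCC[C@H](CC)C/C(Br)=C/[C@]1(CC)C[C@@H](CC)[C@H](CC(=O)OC)OO1 | intermediate
30 | methyl 2-[(3S,4R,6S)-6-[(1E,4S)-2,4-diethyloct-1-en-1-yl]-4,6-diethyl-1,2-dioxan-3-yl]acetate | CCCC[C@H](CC)C/C(=C/[C@]1(CC)C[C@@H](CC)[C@H](CC(=O)OC)OO1)CC | target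

**Step count**

Total: 17 steps. Longest linear sequence: 16 steps (steps 1–14, 16 and 17); step 15 is a one-step branch.

**Steps most likely to fail**

Step 14 (the labelled step). What may go wrong: ionisation of the ring C3–O2 bond in place of the exocyclic C3–OMe bond, loss of a C2 proton from the peroxycarbenium ion to give an enol peroxide, or hydride transfer through the other half-chair, which would erode the C3 configuration. The fallback uses known reactions only; it sets out from acid 10, puts C3–H in place before any peroxide exists, and comes back to the route at 24. LiAlH4 (Et2O, 0 °C) gives the alcohol (2R,4E)-6-[(tert-butyldimethylsilyl)oxy]-2,4-diethylhex-4-en-1-ol F1. Dess–Martin oxidation gives the aldehyde (2R,4E)-6-[(tert-butyldimethylsilyl)oxy]-2,4-diethylhex-4-enal F2, which is taken directly into a Wittig reaction with Ph3P=CHCO2Me to give the enoate methyl (2E,4R,6E)-8-[(tert-butyldimethylsilyl)oxy]-4,6-diethylocta-2,6-dienoate F3. HF·pyridine gives the allylic alcohol methyl (2E,4R,6E)-4,6-diethyl-8-hydroxyocta-2,6-dienoate F4, and Sharpless epoxidation with D-(−)-diethyl tartrate gives the epoxy alcohol methyl (2E,4R)-4-{[(2R,3R)-2-ethyl-3-(hydroxymethyl)oxiran-2-yl]methyl}hex-2-enoate F5. Perhydrolysis with ethereal H2O2 and catalytic H3PMo12O40 should open the epoxide at the tertiary carbon with inversion to the hydroperoxide methyl (2E,4R,6S,7R)-4,6-diethyl-6-hydroperoxy-7,8-dihydroxyoct-2-enoate F6. Et2NH in CF3CH2OH then closes the ring by intramolecular peroxy-Michael addition (O2–C3 bond, chair with both ethyl groups and the forming acetate arm equatorial) to give methyl 2-[(3S,4R,6S)-6-[(1R)-1,2-dihydroxyethyl]-4,6-diethyl-1,2-dioxan-3-yl]acetate F7; any C3 epimer would be removed by chromatography. NaIO4 gives the aldehyde methyl 2-[(3S,4R,6S)-4,6-diethyl-6-formyl-1,2-dioxan-3-yl]acetate F8, and Ramirez olefination with a preformed ylide returns to 24.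

Step 11 (key step). What may go wrong: ionisation of the tertiary epoxide carbon ahead of ring closure (loss of stereospecificity at C6, hydride or alkyl shifts), or acid-induced exchange at the C3 ketal by the liberated diol. The fallback sets out from 19 and comes back at 21; it forms O1–C6 intermolecularly and closes the ring from the other end. Perhydrolysis of 19 with ethereal H2O2 and catalytic H3PMo12O40 should open the epoxide at C6 with inversion to give methyl (4R)-4-[(2S,3R)-2-ethyl-2-hydroperoxy-3,4-dihydroxybutyl]-3-methylidenehexanoate F9. Ozonolysis in CH2Cl2/MeOH at −78 °C converts the methylidene group into the C3 methoxy hydroperoxy ketal methyl (4R)-4-[(2S,3R)-2-ethyl-2-hydroperoxy-3,4-dihydroxybutyl]-3-hydroperoxy-3-methoxyhexanoate F10. Catalytic CSA in MeOH/CH2Cl2 then closes the 1,2-dioxane by peroxyketal exchange, the C6 hydroperoxide displacing H2O2 at C3, to give 21.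

Step 17. What may go wrong: sluggish oxidative addition at the bromide cis to the quaternary C6 centre, β-hydride elimination from the ethylpalladium intermediate (net reduction of the bromide), or E/Z isomerisation. The fallback sets out from 29 and comes back at 30; it replaces the sp3 nucleophile by an sp2 one that cannot undergo β-hydride elimination and then saturates it chemoselectively. Stille coupling of 29 with tributyl(vinyl)stannane (Pd2(dba)3, AsPh3, DMF, 50 °C) gives the diene methyl 2-[(3S,4R,6S)-6-[(1Z,4S)-2-ethenyl-4-ethyloct-1-en-1-yl]-4,6-diethyl-1,2-dioxan-3-yl]acetate F11. Diimide (from KO2CN=NCO2K and AcOH, MeOH/CH2Cl2, rt), which spares O–O bonds and reduces monosubstituted alkenes much faster than trisubstituted ones, should then saturate only the terminal vinyl group and give 30.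

**Further compounds**

F1 | step 14 | (2R,4E)-6-[(tert-butyldimethylsilyl)oxy]-2,4-diethylhex-4-en-1-ol | CC(C)(C)[Si](C)(C)OC/C=C(\CC)C[C@@H](CC)CO
F2 | step 14 | (2R,4E)-6-[(tert-butyldimethylsilyl)oxy]-2,4-diethylhex-4-enal | CC(C)(C)[Si](C)(C)OC/C=C(\CC)C[C@@H](CC)C=O
F3 | step 14 | methyl (2E,4R,6E)-8-[(tert-butyldimethylsilyl)oxy]-4,6-diethylocta-2,6-dienoate | CC(C)(C)[Si](C)(C)OC/C=C(\CC)C[C@@H](CC)/C=C/C(=O)OC
F4 | step 14 | methyl (2E,4R,6E)-4,6-diethyl-8-hydroxyocta-2,6-dienoate | OC/C=C(\CC)C[C@@H](CC)/C=C/C(=O)OC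
F5 | step 14 | methyl (2E,4R)-4-{[(2R,3R)-2-ethyl-3-(hydroxymethyl)oxiran-2-yl]methyl}hex-2-enoate | OC[C@H]1O[C@]1(CC)C[C@@H](CC)/C=C/C(=O)OC
F6 | step 14 | methyl (2E,4R,6S,7R)-4,6-diethyl-6-hydroperoxy-7,8-dihydroxyoct-2-enoate | OC[C@@H](O)[C@@](CC)(OO)C[C@@H](CC)/C=C/C(=O)OC
F7 | step 14 | methyl 2-[(3S,4R,6S)-6-[(1R)-1,2-dihydroxyethyl]-4,6-diethyl-1,2-dioxan-3-yl]acetate | OC[C@@H](O)[C@]1(CC)C[C@@H](CC)[C@H](CC(=O)OC)OO1
F8 | step 14 | methyl 2-[(3S,4R,6S)-4,6-diethyl-6-formyl-1,2-dioxan-3-yl]acetate | O=C[C@]1(CC)C[C@@H](CC)[C@H](CC(=O)OC)OO1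
F9 | step 11 | methyl (4R)-4-[(2S,3R)-2-ethyl-2-hydroperoxy-3,4-dihydroxybutyl]-3-methylidenehexanoate | OC[C@@H](O)[C@@](CC)(OO)C[C@@H](CC)C(=C)CC(=O)OC
F10 | step 11 | methyl (4R)-4-[(2S,3R)-2-ethyl-2-hydroperoxy-3,4-dihydroxybutyl]-3-hydroperoxy-3-methoxyhexanoate | OC[C@@H](O)[C@@](CC)(OO)C[C@@H](CC)C(OC)(OO)CC(=O)OC
F11 | step 17 | methyl 2-[(3S,4R,6S)-6-[(1Z,4S)-2-ethenyl-4-ethyloct-1-en-1-yl]-4,6-diethyl-1,2-dioxan-3-yl]acetate | CCCC[C@H](CC)C/C(=C/[C@]1(CC)C[C@@H](CC)[C@H](CC(=O)OC)OO1)C=C
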